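The maple run climbs from 3.8 % at 3.00 h to 19.4 % at 15.0 h, and the cedar run climbs from 13.8 % at 3.00 h to 51.3 % at 10.0 h.

in all of them: starting material 0.13 M

| run | partner | free catalyst | temperature | remark | time |
|---|---|---|---|---|---|
| maple | 0.137 M (fed, over 2.5 h) | 0.65 mM | −25 °C | run made earlier; the fed solution adds 0.10 times the starting volume |  |
| cedar | 0.137 M (fed, over 2.5 h) | 0.98 mM | −10 °C | run made earlier; the fed solution adds 0.10 times the starting volume |  |
| south-east | 0.137 M (fed, over 10 h) | 1.3 mM |  | at −20 °C throughout; the fed solution adds 0.10 times the starting volume | 25 h |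
| north-west | 0.137 M (fed, over 2.5 h) | 1.3 mM |  | at −20 °C until 2.5 h, from then on at 0 °C; the fed solution adds 0.10 times the starting volume | 25 h |

| run | time / h | product / % |
|---|---|---|
| maple | 1.00 | 0.1 |
| maple | 3.00 | 3.8 |
| maple | 5.00 | 5.8 |
| maple | 8.00 | 9.5 |
| maple | 12.0 | 15.2 |
| maple | 15.0 | 19.4 |
| cedar | 0.833 | 1.2 |
| cedar | 1.33 | 3.7 |
| cedar | 2.00 | 6.9 |
| cedar | 3.00 | 13.8 |
| cedar | 6.00 | 31.8 |
| cedar | 10.0 | 51.3 |

(each reading ± 0.3 percentage points)

- the flask that ends with the higher amount of product, in percent of the starting material charged, or "neither" when 2 percentage points or less lies between them (south-east / north-west / neither)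
- final product, as a percentage of the starting material charged, in south-east
- final product, as a percentage of the starting material charged, in north-west

- charges are per starting volume, the dose included; the dosed solution carries all of it

Replace each curve by its mean slope, with the clock of each run started at the middle of its own 2.5 h feed, and divide by the catalyst charged. In moles of product per mole of catalyst per hour, the last readings give 2.82 h⁻¹ in maple at −25 °C and 7.78 h⁻¹ in cedar at −10 °C. A logarithmic line through them gives 3.96 h⁻¹ at −20 °C, and this mean turnover frequency is what you carry.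

In south-east, partner enters on average at half of its 10 h feed, so you count 20.0 h of running and reckon 79.1 %.

In north-west, the same line extrapolated to 0 °C gives 15.3 h⁻¹. At that rate the remaining charge takes 6.22 h of the 22.5 h at hand, so you expect north-west to end close to complete, above the 79.1 % of south-east.

The forecast said north-west, with 68 % in south-east and 93 % in north-west, where the warm stretch “would nearly finish it”. The flasks give 76.7 % in south-east and 91.2 % in north-west, so north-west ends higher.

    starting material + free catalyst → catalyst intermediate A (k = 1790 M⁻¹ h⁻¹, Ea = 40.0 kJ mol⁻¹)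
    partner + catalyst intermediate A ⇌ catalyst intermediate B (K = 3.53 M⁻¹, k = 1190 M⁻¹ h⁻¹, Ea = 54.0 kJ mol⁻¹, ΔH = −61.0 kJ mol⁻¹)
    catalyst intermediate B → by-product + catalyst intermediate C (k = 33.7 h⁻¹, Ea = 65.0 kJ mol⁻¹)
    catalyst intermediate C ⇌ free catalyst + product (K = 8.20 M, k = 9.81 h⁻¹, Ea = 79.0 kJ mol⁻¹, ΔH = −21.0 kJ mol⁻¹)
    2 partner → homo dimer (k = 0.0166 M⁻¹ h⁻¹, Ea = 67.0 kJ mol⁻¹)
    (constants at −20 °C)

Read back, south-east's result is a mean turnover frequency of 3.83 h⁻¹ against the carried 3.96 h⁻¹. North-west, between 2.50 h and 12.5 h, ran at 6.80 h⁻¹, less than the extrapolated 15.3 h⁻¹. A neighbour of north-west charged with 3.3 × 10⁻⁴ M of free catalyst reckons to 88.6 % by the same mean. That neighbour ends at 46.6 %, with 53.1 % of its starting material and 26 % of its partner left, and 0.0185 M of homo dimer.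

(The earlier runs and the new flask were computed for substances that don't exist, and the scatter is random.)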